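**Time fixed.** At 25 min the new flasks are stopped, each charged with 0.25 M of starting material, and they differ in their loading of free catalyst.

| setting | Wednesday's | Sunday's | south | north-east | north | south-east |
|---|---|---|---|---|---|---|
| starting material | 0.25 M | 0.25 M | 0.25 M | 0.25 M | 0.25 M | 0.25 M |
| free catalyst | 4 mol% | 24 mol% | 8 mol% | 12 mol% | 20 mol% | 30 mol% |
| remark | run made earlier | run made earlier |  |  |  |  |
| time |  |  | 25 min | 25 min | 25 min | 25 min |

- Wednesday's (time / min: target / %, starting material / %): 6.00: 8, 92; 12.0: 13, 85; 20.0: 20, 74; 25.0: 25, 67
- Sunday's (time / min: target / %, starting material / %): 3.00: 13, 74; 8.00: 35, 49; 15.0: 58, 26; 25.0: 73, 14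

(standard deviation of a reading: 2 percentage points)

- amount of target at the end, in percent of the starting material charged for south, north-east, north, south-east, in this order
- the shape of the row from first to last (rises, then falls / falls, then rises / hardly changes / rises all the way / falls all the way)

- "hardly changes" means that all values lie within two and a half points (for a concentration: within two and a half percent of the largest)

**Zero of scale.** The zero of the scale is strict proportion: the logarithm of the fraction of starting material left grows with loading times time, a pseudo-first-order decay. At 25.0 min, Sunday's loading is 6.00 times Wednesday's, but the reading of Sunday's logarithm is 4.91 times Wednesday's, less than proportion gives. Summing both logarithms over both products of loading and time gives 0.338 min⁻¹ per unit of loading, as a reading with its scatter.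

**Halving loading.** That reading gives 8.20%, the halving loading: the step of loading that leaves half of c(starting material) at 25 min.

**The curve.** What follows is a reckoning separate from the forecast. Against loading, starting material left at 25 min starts down at 8.5 percentage points per mol%. It crosses half at 8.20%, reaches a quarter at 16.4%, and reaches 12.5% at 24.6%, flattening towards zero. South, north-east, north and south-east therefore keep 50.9%, 36.3%, 18.4% and 7.92%. Target read below the consumed share at 25.0 min on Wednesday and on Sunday, so it is expected below the reckoned share here, 49.1% to 92.1%; that share rises along the row, and the row is expected to rise with it.

**The forecast.** It gives 44%, 58%, 69% and 78%, and rises all the way: “There is no sign of target being consumed, so the row rises throughout, flattening at high loading.” For south it leaves 46% of the starting material, against 50.9% here.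

**The flask.** The row is 44.0%, 56.0%, 68.9% and 73.5%: rises all the way.

    starting material + free catalyst → catalyst intermediate (k = 0.0480 M⁻¹ s⁻¹)
    target + free catalyst ⇌ isomer of the product + free catalyst, rate k2*[free catalyst]*[target] forward; the back reaction follows from the equilibrium constant (K = 0.720, k = 8.80 × 10⁻⁴ M⁻¹ s⁻¹)
    catalyst intermediate ⇌ free catalyst + target (K = 0.160 M, k = 0.0100 s⁻¹)

South holds 51% of its starting material against the 50.9% from the halving loading, and south-east holds 7.7% against 7.92%. In south, the half-life of target by the forward rate of the loss to isomer of the product alone, taken at 25.0 min, is 25 h, longer than the 25 min run, and isomer of the product stands there at 0.279% after 25.0 min.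

The earlier runs and the new flask stem from a simulated flask with constants of no real substance; noise was put on by code.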